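**Retrosynthetic overview**

- Vidalol B comes from its heptamethyl ether by cleavage of all seven aryl methyl ethers in the last step.
- The heptamethyl ether is cut at both CH2–C1' bonds (bridge to outer ring): a central bis(tosylhydrazone) is joined twice to (2,3-dibromo-4,5-dimethoxyphenyl)boronic acid in one base-mediated, metal-free operation.
- The bis(tosylhydrazone) comes from 1,3,5-trimethoxybenzene by twofold Rieche formylation, bromination of the last ring C–H and condensation with tosylhydrazide.
- The boronic acid comes from 5-bromo-2-methoxyphenol: the free OH places iodine para and bromine ortho, then O-methylation and iodine–magnesium exchange with borate trapping put boron on the carbon next to C–Br.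
- Feature: each CH2 bridge links a central-ring carbon flanked by two oxygen-bearing carbons to outer-ring C-1', which sits next to C-2'–Br; five aryl C–Br bonds must never meet a transition metal. No ring is formed; all three benzene rings come from the starting materials.

Key step: step 8

Assumption: both C=N bonds of the bis(tosylhydrazone) are taken as E, the usual thermodynamic geometry; the geometry is lost when the diazo groups form.

Remark: the boronic acid is built by phenol-directed halogenation rather than by deprotonating 3,4-dibromoveratrole, because the site of deprotonation there (next to Br or next to OMe) is not secure.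

**Step 1**
Reactants: 1 1,3,5-trimethoxybenzene
Product: 3 2,4,6-trimethoxybenzene-1,3-dicarbaldehyde, via bis(α-chloro ether) 2 (not isolated)
Conditions: Cl2CHOMe (3 equiv), TiCl4 (4.5 equiv), CH2Cl2, 0 °C to rt; then ice/1 M HCl
Reagents that add atoms: dichloromethyl methyl ether, COC(Cl)Cl; water, O
Why: Rieche formylation (Friedel–Crafts type): every free position of 1 is ortho to two methoxy groups and para to the third, the monoaldehyde stage is still activated enough for a second attack at an equivalent position so that only one dialdehyde can form, and the α-chloro ether 2 is hydrolysed to the aldehyde on aqueous work-up.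

**Step 2**
Reactants: 3 2,4,6-trimethoxybenzene-1,3-dicarbaldehyde
Product: 4 5-bromo-2,4,6-trimethoxybenzene-1,3-dicarbaldehyde
Conditions: NBS (1.1 equiv), DMF, rt, dark
Reagents that add atoms: N-bromosuccinimide, O=C1CCC(=O)N1Br
Why: Electrophilic aromatic bromination: the only ring C–H left is ortho to two methoxy groups, para to the third and meta to both formyl groups, so substitution there should be faster than any ipso attack.

**Step 3**
Reactants: 4 5-bromo-2,4,6-trimethoxybenzene-1,3-dicarbaldehyde; 5 tosylhydrazide (4-methylbenzenesulfonohydrazide)
Product: 6 (E,E)-5-bromo-2,4,6-trimethoxyisophthalaldehyde bis(tosylhydrazone)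
Conditions: 5 (2.1 equiv), MeOH, 60 °C
Reagents that add atoms: none
Why: Hydrazone formation by condensation of an aldehyde with a sulfonylhydrazide: both formyl groups should react, the product should crystallise from methanol, and the E geometry with aryl and NHTs anti is the thermodynamically preferred one.

**Step 4**
Reactants: 7 5-bromo-2-methoxyphenol
Product: 8 5-bromo-4-iodo-2-methoxyphenol
Conditions: NIS (1.05 equiv), TsOH·H2O (10 mol %), MeCN, 0 °C to rt
Reagents that add atoms: N-iodosuccinimide, O=C1CCC(=O)N1I
Why: Electrophilic aromatic iodination directed by the free phenol: C-4 is para to OH and less hindered than C-6 (between OH and Br), while the para position of the methoxy group is already taken by bromine.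

**Step 5**
Reactants: 8 5-bromo-4-iodo-2-methoxyphenol
Product: 9 2,3-dibromo-4-iodo-6-methoxyphenol
Conditions: NBS (1.05 equiv), i-Pr2NH (10 mol %), CH2Cl2, 0 °C to rt
Reagents that add atoms: N-bromosuccinimide, O=C1CCC(=O)N1Br
Why: Amine-mediated ortho-bromination of a phenol (electrophilic aromatic substitution): C-6 is the only C–H still activated by the OH group, and delivery of bromine through the N-bromoamine hydrogen-bonded to the phenol should favour it over ipso attack at the C–I carbon.

**Step 6**
Reactants: 9 2,3-dibromo-4-iodo-6-methoxyphenol
Product: 10 2,3-dibromo-1-iodo-4,5-dimethoxybenzene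
Conditions: MeI (1.5 equiv), K2CO3 (2 equiv), DMF, rt
Reagents that add atoms: iodomethane, CI
Why: Williamson ether synthesis: K2CO3 forms the ortho-bromophenoxide, MeI alkylates it, and none of the three aryl halides reacts under these conditions.

**Step 7**
Reactants: 10 2,3-dibromo-1-iodo-4,5-dimethoxybenzene
Product: 13 (2,3-dibromo-4,5-dimethoxyphenyl)boronic acid, via arylmagnesium chloride 11 (not isolated), via dimethyl arylboronate 12 (not isolated)
Conditions: i-PrMgCl·LiCl (1.05 equiv), THF, −40 °C; B(OMe)3 (2 equiv), −40 °C to rt; 1 M HCl
Reagents that add atoms: trimethyl borate, COB(OC)OC; water, O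
Why: Iodine–magnesium exchange followed by borate trapping: the C–I bond exchanges far faster than either C–Br bond at −40 °C, the ortho-bromoarylmagnesium 11 should not eliminate to an aryne at this temperature, and hydrolysis of boronate 12 releases the boronic acid.

**Step 8**
Reactants: 6 (E,E)-5-bromo-2,4,6-trimethoxyisophthalaldehyde bis(tosylhydrazone); 13 (2,3-dibromo-4,5-dimethoxyphenyl)boronic acid
Product: 16 2-bromo-4,6-bis(2,3-dibromo-4,5-dimethoxybenzyl)-1,3,5-trimethoxybenzene (vidalol B heptamethyl ether), via bis(diazomethyl)arene 14 (not isolated), via bis(benzylic boronic acid) 15 (not isolated)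
Conditions: 13 (4 equiv), K2CO3 (6 equiv), 1,4-dioxane, 110 °C, argon
Reagents that add atoms: none
Why: K2CO3 deprotonates each N–H and the hydrazone anions lose sulfinate at 110 °C (Bamford–Stevens) to give bis(diazo) compound 14; each nucleophilic diazo carbon binds the empty orbital of boron in 13, the 2,3-dibromo-4,5-dimethoxyphenyl group shifts from boron to carbon as N2 leaves, and the doubly benzylic boronic acid 15 is protodeboronated under the basic conditions to the two CH2 bridges. The closest known reaction type is the metal-free reductive coupling of aldehyde N-tosylhydrazones with arylboronic acids, run here twice on one arene. No ring is closed and no stereocentre remains, since both boron-bearing carbons of 15 end as CH2 groups. The step needs chemoselectivity toward five aryl C–Br bonds, which the absence of any transition metal, organolithium or hydride secures, and regiochemistry on the outer rings, which is fixed because the migrating carbon is the one that carried boron. The electron-rich 2,4,6-trimethoxyaryl diazo carbons are good nucleophiles toward boron, and the excess of 13 should outrun carbene and azine pathways and make up for base-induced protodeboronation of 13.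

**Step 9**
Reactants: 16 vidalol B heptamethyl ether
Product: 17 vidalol B (2-bromo-4,6-bis(2,3-dibromo-4,5-dihydroxybenzyl)benzene-1,3,5-triol)
Conditions: BBr3 (12 equiv), CH2Cl2, −78 °C to rt; then ice-water
Reagents that add atoms: none
Why: O-Demethylation of aryl methyl ethers by BBr3: bromide attacks each O-methyl group of the boron-complexed ether, the aryl C–Br bonds and the two diarylmethane C–C bonds are not touched, and aqueous work-up frees the seven phenols.

**Compound list**

1 | 1,3,5-trimethoxybenzene | COc1cc(OC)cc(OC)c1 | starting material
2 | 1,3-bis[chloro(methoxy)methyl]-2,4,6-trimethoxybenzene (mixture of diastereomers, not isolated) | COC(Cl)c1c(OC)cc(OC)c(C(Cl)OC)c1OC | intermediate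
3 | 2,4,6-trimethoxybenzene-1,3-dicarbaldehyde | COc1cc(OC)c(C=O)c(OC)c1C=O | intermediate
4 | 5-bromo-2,4,6-trimethoxybenzene-1,3-dicarbaldehyde | COc1c(Br)c(OC)c(C=O)c(OC)c1C=O | intermediate
5 | tosylhydrazide (4-methylbenzenesulfonohydrazide) | Cc1ccc(cc1)S(=O)(=O)NN | starting material
6 | (E,E)-5-bromo-2,4,6-trimethoxyisophthalaldehyde bis(tosylhydrazone) | COc1c(/C=N/NS(=O)(=O)c2ccc(C)cc2)c(OC)c(Br)c(OC)c1/C=N/NS(=O)(=O)c3ccc(C)cc3 | intermediate
7 | 5-bromo-2-methoxyphenol | COc1ccc(Br)cc1O | starting material
8 | 5-bromo-4-iodo-2-methoxyphenol | COc1cc(I)c(Br)cc1O | intermediate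
9 | 2,3-dibromo-4-iodo-6-methoxyphenol | COc1cc(I)c(Br)c(Br)c1O | intermediate
10 | 2,3-dibromo-1-iodo-4,5-dimethoxybenzene | COc1cc(I)c(Br)c(Br)c1OC | intermediate
11 | (2,3-dibromo-4,5-dimethoxyphenyl)magnesium chloride (LiCl complex, not isolated) | COc1cc([Mg]Cl)c(Br)c(Br)c1OC | intermediate
12 | dimethyl (2,3-dibromo-4,5-dimethoxyphenyl)boronate (not isolated) | COB(OC)c1cc(OC)c(OC)c(Br)c1Br | intermediate
13 | (2,3-dibromo-4,5-dimethoxyphenyl)boronic acid | OB(O)c1cc(OC)c(OC)c(Br)c1Br | intermediate
14 | 3-bromo-1,5-bis(diazomethyl)-2,4,6-trimethoxybenzene (not isolated) | COc1c(C=[N+]=[N-])c(OC)c(Br)c(OC)c1C=[N+]=[N-] | intermediate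
15 | [(5-bromo-2,4,6-trimethoxy-1,3-phenylene)bis[(2,3-dibromo-4,5-dimethoxyphenyl)methylene]]diboronic acid (mixture of diastereomers, not isolated) | COc1c(C(B(O)O)c2cc(OC)c(OC)c(Br)c2Br)c(OC)c(Br)c(OC)c1C(B(O)O)c3cc(OC)c(OC)c(Br)c3Br | intermediate
16 | 2-bromo-4,6-bis(2,3-dibromo-4,5-dimethoxybenzyl)-1,3,5-trimethoxybenzene (vidalol B heptamethyl ether) | COc1c(Cc2cc(OC)c(OC)c(Br)c2Br)c(OC)c(Br)c(OC)c1Cc3cc(OC)c(OC)c(Br)c3Br | intermediate
17 | vidalol B | Oc1cc(Cc2c(O)c(Br)c(O)c(Cc3cc(O)c(O)c(Br)c3Br)c2O)c(Br)c(Br)c1O | target

**Step count and risks**

Total step count: 9. Longest linear sequence: 6 steps (7 → 8 → 9 → 10 → 13 → 16 → 17).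

Steps most likely to fail:

Step 8. The second coupling may stall after the first. The ortho-bromo boronic acid may lose boron under base before it captures a diazo carbon. The electron-rich diazo groups may lose nitrogen thermally and go on to azines or insert into an ortho-methoxy C–H. The fallback sets out from 10 and 4 and comes back at 16. Iodide 10 is converted into arylmagnesium chloride 11 as in step 7 (i-PrMgCl·LiCl, THF, −40 °C), and 11 (2.3 equiv) is added to dialdehyde 4 to give (5-bromo-2,4,6-trimethoxy-1,3-phenylene)bis[(2,3-dibromo-4,5-dimethoxyphenyl)methanol] F1. Ionic hydrogenation of F1 (Et3SiH, CF3CO2H, CH2Cl2, 0 °C) should remove both doubly benzylic hydroxyl groups through cations stabilised by the trimethoxyaryl ring and give 16. The only metal used is magnesium at low temperature, so the C–Br bonds should survive.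

Step 1. Formylation may stop at the monoaldehyde because the first formyl group, bound to TiCl4, deactivates the ring. TiCl4 may also cleave a methoxy group next to the new carbonyl. The fallback sets out from 1 and comes back at 4, so it also replaces step 2. Exhaustive bromination of 1 (NBS, 3.1 equiv, MeCN, rt) should give 2,4,6-tribromo-1,3,5-trimethoxybenzene F2. Two rounds of bromine–lithium exchange and DMF quench in one flask (n-BuLi, THF, −78 °C; DMF; n-BuLi; DMF; then 1 M HCl) should turn two of the three equivalent C–Br positions into formyl groups and leave the third bromine, giving 4.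

Step 5. Electrophilic bromine may attack ipso at the iodine-bearing carbon para to OH, which would scramble the halogens, or substitution at the crowded site between OH and Br may be slow. The fallback sets out from 7 and comes back at 9 with the order of halogenation reversed. Ortho-directed bromination of 7 (NBS, i-Pr2NH cat., CH2Cl2, 0 °C) should give 2,3-dibromo-6-methoxyphenol F3, to be separated from any para isomer. Iodination of F3 (NIS, TsOH cat., MeCN) at the one remaining OH-activated position, para to OH, should give 9. No C–I bond is then exposed to a brominating agent.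

**Further compounds**

F1 | step 8 | (5-bromo-2,4,6-trimethoxy-1,3-phenylene)bis[(2,3-dibromo-4,5-dimethoxyphenyl)methanol] (mixture of diastereomers) | COc1c(C(O)c2cc(OC)c(OC)c(Br)c2Br)c(OC)c(Br)c(OC)c1C(O)c3cc(OC)c(OC)c(Br)c3Br
F2 | step 1 | 2,4,6-tribromo-1,3,5-trimethoxybenzene | COc1c(Br)c(OC)c(Br)c(OC)c1Br
F3 | step 5 | 2,3-dibromo-6-methoxyphenol | COc1ccc(Br)c(Br)c1O
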